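**Retrosynthetic overview**

1. The CH2 bridge is cut last: target 17 ⇒ isobutyrylfilicinic acid 10 + chromene 15 + formaldehyde (Knoevenagel/Michael union; each half has a single free nucleophilic carbon).
2. 10 ⇒ filicinic acid 9 (C-acylation) ⇒ dienone 8 (hydrolysis). The six-membered carbocycle of 8 is not closed as such: it is grown from cyclobutenone 4 by insertion of the two carbons of ethoxyacetylene (4π opening / [2+2] / 4π opening / 6π closure). 4 comes from dimethylketene + ethoxyacetylene.
3. Enabling feature: in the carbocyclic trione ring the sp3 carbon C4 (CMe2) lies between two oxygen-bearing sp2 carbons, and O-bearing carbons alternate with C–H/C–C carbons around the ring. CMe2–C(=O) is a dimethylketene unit and each HC=C–O pair is an ynol ether. The quaternary carbon, as terminus of the 6π closure, blocks aromatisation, so the dienone survives.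
4. 15 ⇒ propargyl ether 14 (Au-catalysed 6-endo hydroarylation) ⇒ acylphloroglucinol 12 ⇒ phloroglucinol 11. Isobutyryl chloride 1 supplies both acyl groups and the CMe2–C=O unit.
5. Ring order: cyclobutenone (step 1) → trione carbocycle by two-carbon ring expansion (step 2); the benzene ring is bought; the pyran ring is closed in step 7.

Key step: step 2

Assumption: the enolised β-triketone ring is drawn as one tautomer and all tautomers are treated as the same compound; the target has no stereocentre, so no configuration has to be set.

**Route**

Step 1
Reactants: 1 isobutyryl chloride (2-methylpropanoyl chloride); 2 ethoxyacetylene (ethyl ethynyl ether)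
Product: 4 3-ethoxy-4,4-dimethylcyclobut-2-en-1-one, via dimethylketene 3 (not isolated)
Conditions: Et3N (1.2 equiv), Et2O, rt → reflux
Reagents that add atoms: none
Why: Dehydrochlorination should give dimethylketene, which undergoes the standard polar ketene–alkoxyalkyne [2+2] cycloaddition (nucleophilic alkyne CH carbon to the ketene carbonyl carbon, alkoxy carbon to CMe2) to give the 3-alkoxycyclobutenone.

Step 2
Reactants: 4 3-ethoxy-4,4-dimethylcyclobut-2-en-1-one; 2 ethoxyacetylene
Product: 8 3,5-diethoxy-6,6-dimethylcyclohexa-2,4-dien-1-one, via vinylketene 5 (not isolated), via alkenylcyclobutenone 6 (not isolated), via dienylketene 7 (not isolated)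
Conditions: 2 (3 equiv), PhMe, sealed tube, 100 °C
Reagents that add atoms: none
Why: Thermal 4π-electrocyclic opening of 4 (cleavage of the C1–C4 bond) should give vinylketene 5, which is intercepted by the ynol ether in a regioselective [2+2] cycloaddition to give 4-alkenylcyclobutenone 6; a second 4π opening gives dienylketene 7 and 6π-electrocyclisation delivers 8, so that the four ring carbons of 4 and the two alkyne carbons end up in the six-membered ring (net two-carbon ring expansion of the cyclobutenone). The closest known reaction type is the Danheiser cyclobutenone–alkoxyalkyne annulation, here in its 4,4-disubstituted mode, where the quaternary terminus forbids enolisation to a phenol and the cyclohexa-2,4-dienone is the end product. The six-membered ring closes by thermal disrotatory 6π-electrocyclisation of the dienylketene whose ketene and isopropylidene termini are cis, forming the bond between the ketene carbon (future C=O) and the CMe2 carbon; the unproductive geometric isomer reverts to 6 and is recycled. No stereocentre is formed. The step needs head-to-tail regioselectivity in the [2+2] event, secured by the polarisation of the ynol ether (its unsubstituted nucleophilic carbon bonds to the electrophilic ketene carbon, the alkoxy-bearing carbon to the ketene α-carbon), which places the three oxygens 1,3,5 with the gem-dimethyl carbon between two of them. Chemoselectivity for the ketene C=C bond over the enol-ether alkene of 5 follows from the usual behaviour of vinylketenes as 2π partners.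

Step 3
Reactants: 8 3,5-diethoxy-6,6-dimethylcyclohexa-2,4-dien-1-one
Product: 9 filicinic acid (3,5-dihydroxy-4,4-dimethylcyclohexa-2,5-dien-1-one)
Conditions: 2 M aq. HCl, THF, 60 °C
Reagents that add atoms: water, O
Why: Acid hydrolysis of the two vinylogous ethyl esters by addition–elimination of water at C3 and C5; the quaternary carbon prevents aromatisation, so the enolised trione should result.

Step 4
Reactants: 9 filicinic acid; 1 isobutyryl chloride
Product: 10 isobutyrylfilicinic acid (3,5-dihydroxy-4,4-dimethyl-2-(2-methylpropanoyl)cyclohexa-2,5-dien-1-one)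
Conditions: AlCl3 (3 equiv), PhNO2, rt → 60 °C; aq. HCl work-up
Reagents that add atoms: none
Why: Friedel–Crafts C-acylation of the enolised cyclic triketone; the two ring CH positions of 9 are equivalent and the first acyl group deactivates the ring against a second.

Step 5
Reactants: 11 phloroglucinol; 1 isobutyryl chloride
Product: 12 2-methyl-1-(2,4,6-trihydroxyphenyl)propan-1-one
Conditions: AlCl3 (4 equiv), PhNO2/CH2Cl2, 0 → 40 °C; aq. HCl work-up
Reagents that add atoms: none
Why: Friedel–Crafts acylation of the threefold-symmetric, highly activated arene; all ring positions are equivalent and the ketone product is deactivated, so mono-acylation should dominate.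

Step 6
Reactants: 12 2-methyl-1-(2,4,6-trihydroxyphenyl)propan-1-one; 13 3-chloro-3-methylbut-1-yne
Product: 14 1-[2,6-dihydroxy-4-(2-methylbut-3-yn-2-yloxy)phenyl]-2-methylpropan-1-one
Conditions: DBU (1.1 equiv), CuCl2·2H2O (1 mol %), MeCN, 0 °C → rt
Reagents that add atoms: none
Why: Copper-catalysed propargylic etherification of the mono-phenoxide (via a copper acetylide/allenylidene); the 4-OH, para to the ketone and outside the chelate, is the most acidic and most nucleophilic, so one equivalent of base should direct the tertiary propargyl group to it.

Step 7
Reactants: 14 1-[2,6-dihydroxy-4-(2-methylbut-3-yn-2-yloxy)phenyl]-2-methylpropan-1-one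
Product: 15 1-(5,7-dihydroxy-2,2-dimethyl-2H-chromen-6-yl)-2-methylpropan-1-one
Conditions: Ph3PAuNTf2 (3 mol %), CH2Cl2, rt
Reagents that add atoms: none
Why: Gold(I)-catalysed 6-endo-dig intramolecular hydroarylation of the aryl propargyl ether at either of the two equivalent ring carbons ortho to the ether oxygen; the O–CMe2 bond is never broken, so the pyran oxygen is necessarily the one para to the acyl group, which fixes the 6-acyl-5,7-dihydroxy pattern.

Step 8
Reactants: 10 isobutyrylfilicinic acid; 15 1-(5,7-dihydroxy-2,2-dimethyl-2H-chromen-6-yl)-2-methylpropan-1-one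
Product: 17 target CNP0318758.0, via methylidene trione 16 (not isolated)
Conditions: 37% aq. HCHO (1.0 equiv), 1% aq. KOH, 0 °C → rt, short contact time; then 1 M HCl
Reagents that add atoms: formaldehyde, C=O
Why: Knoevenagel condensation of the β-triketone 10 with formaldehyde should give enetrione 16, which is trapped in a Michael (Friedel–Crafts-type) addition by C8 of the phenoxide of 15 — the classical formaldehyde methylene-bridging of acylfilicinic acids with acylphloroglucinols; each partner has one free nucleophilic carbon, so only one cross-coupled constitution is possible.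

**Compound list**

1 | isobutyryl chloride | CC(C)C(Cl)=O | starting material
2 | ethoxyacetylene | CCOC#C | starting material
3 | dimethylketene | CC(C)=C=O | intermediate
4 | 3-ethoxy-4,4-dimethylcyclobut-2-en-1-one | CCOC1=CC(=O)C1(C)C | intermediate
5 | vinylketene: 3-ethoxy-4-methylpenta-1,3-dien-1-one | O=C=CC(OCC)=C(C)C | intermediate
6 | alkenylcyclobutenone: 3-ethoxy-4-(1-ethoxy-2-methylprop-1-en-1-yl)cyclobut-2-en-1-one | CCOC1=CC(=O)C1C(OCC)=C(C)C | intermediate
7 | dienylketene: (3E)-3,5-diethoxy-6-methylhepta-1,3,5-trien-1-one (ketene and isopropylidene termini cis) | O=C=C/C(OCC)=C\C(OCC)=C(C)C | intermediate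
8 | 3,5-diethoxy-6,6-dimethylcyclohexa-2,4-dien-1-one | CCOC1=CC(=O)C(C)(C)C(OCC)=C1 | intermediate
9 | filicinic acid (3,5-dihydroxy-4,4-dimethylcyclohexa-2,5-dien-1-one) | CC1(C)C(O)=CC(=O)C=C1O | intermediate
10 | isobutyrylfilicinic acid (3,5-dihydroxy-4,4-dimethyl-2-(2-methylpropanoyl)cyclohexa-2,5-dien-1-one) | CC(C)C(=O)C1=C(O)C(C)(C)C(O)=CC1=O | intermediate
11 | phloroglucinol | Oc1cc(O)cc(O)c1 | starting material
12 | 2-methyl-1-(2,4,6-trihydroxyphenyl)propan-1-one | CC(C)C(=O)c1c(O)cc(O)cc1O | intermediate
13 | 3-chloro-3-methylbut-1-yne | CC(C)(Cl)C#C | starting material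
14 | 1-[2,6-dihydroxy-4-(2-methylbut-3-yn-2-yloxy)phenyl]-2-methylpropan-1-one | CC(C)C(=O)c1c(O)cc(OC(C)(C)C#C)cc1O | intermediate
15 | 1-(5,7-dihydroxy-2,2-dimethyl-2H-chromen-6-yl)-2-methylpropan-1-one | CC(C)C(=O)c1c(O)cc2OC(C)(C)C=Cc2c1O | intermediate
16 | methylidene trione: 3-hydroxy-4,4-dimethyl-6-methylidene-2-(2-methylpropanoyl)cyclohex-2-ene-1,5-dione | CC(C)C(=O)C1=C(O)C(C)(C)C(=O)C(=C)C1=O | intermediate
17 | 6-{[5,7-dihydroxy-2,2-dimethyl-6-(2-methylpropanoyl)-2H-chromen-8-yl]methyl}-3,5-dihydroxy-4,4-dimethyl-2-(2-methylpropanoyl)cyclohexa-2,5-dien-1-one (CNP0318758.0) | CC(C)C(=O)C1=C(O)C(C)(C)C(O)=C(Cc2c(O)c(C(=O)C(C)C)c(O)c3c2OC(C)(C)C=C3)C1=O | target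

**Step count**

Total: 8 steps. Longest linear sequence: 5 steps (1 → 2 → 3 → 4 → 8); the chromene branch is 3 steps (5 → 6 → 7) before the union.

**Steps most likely to fail**

Step 2. The opening of the gem-dimethylcyclobutenone requires inward rotation of a methyl group and may need a temperature at which ethoxyacetylene is consumed by retro-ene fragmentation; the vinylketene could also be drained by a 1,5-hydrogen shift from its cis-methyl group or by oligomerisation before the ynol ether captures it. The fallback sets out from 1 and returns at 8; it keeps the ring expansion but makes the vinylketene without opening 4. Acylation of the lithium enolate of ethyl acetate (LDA, THF, −78 °C, 2 equiv of enolate) with 1 should give ethyl 4-methyl-3-oxopentanoate F1. O-Ethylation with triethyl orthoformate (cat. H2SO4, EtOH) should give ethyl (E)-3-ethoxy-4-methylpent-2-enoate F2. Saponification (LiOH, aq. THF, then acid) should give (E)-3-ethoxy-4-methylpent-2-enoic acid F3, and oxalyl chloride (cat. DMF, CH2Cl2) should give (E)-3-ethoxy-4-methylpent-2-enoyl chloride F4. Treatment of F4 with Et3N in the presence of 2 at room temperature should generate vinylketene 5 by 1,4-dehydrochlorination and give cyclobutenone 6 by [2+2] cycloaddition. Cyclobutenone 6 carries a hydrogen at C4 and should undergo the 4π-opening/6π-closure ring expansion to 8 on warming to about 80 °C.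

Step 8. The same methylene transfer can couple each partner with itself, and prolonged exposure to alkali can scramble the methylene bridge between the halves. The fallback sets out from 15 and returns at 17; it makes the chromene the only electrophile. Mannich reaction of 15 with aqueous dimethylamine and formaldehyde (EtOH, rt) should give 1-{8-[(dimethylamino)methyl]-5,7-dihydroxy-2,2-dimethyl-2H-chromen-6-yl}-2-methylpropan-1-one F5. Heating F5 with 10 (dioxane, 100 °C) should expel dimethylamine to give the ortho-quinone methide F6, which is captured at its exocyclic carbon by the enol carbon of 10 to give 17. Neither component then has a second nucleophilic carbon, so self-coupling is excluded.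

Step 7. The Lewis-acidic gold catalyst could ionise the tertiary propargylic C–O bond (loss of the ether) or be sequestered by the chelating acylphenol, stalling the hydroarylation. The fallback sets out from 14 and returns at 15. Thermal aryl propargyl ether Claisen rearrangement (N,N-diethylaniline, 180 °C) should give 1-[2,4,6-trihydroxy-3-(3-methylbuta-1,2-dien-1-yl)phenyl]-2-methylpropan-1-one F7, which should close in the same flask by 1,5-hydrogen shift and oxa-6π-electrocyclisation to 15. In this variant the closure can also engage the 2-hydroxyl, so a regioisomer separation would be needed.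

**Further compounds**

F1 | step 2 | ethyl 4-methyl-3-oxopentanoate | CCOC(=O)CC(=O)C(C)C
F2 | step 2 | ethyl (E)-3-ethoxy-4-methylpent-2-enoate | CCOC(=O)/C=C(/OCC)C(C)C
F3 | step 2 | (E)-3-ethoxy-4-methylpent-2-enoic acid | OC(=O)/C=C(/OCC)C(C)C
F4 | step 2 | (E)-3-ethoxy-4-methylpent-2-enoyl chloride | ClC(=O)/C=C(/OCC)C(C)C
F5 | step 8 | 1-{8-[(dimethylamino)methyl]-5,7-dihydroxy-2,2-dimethyl-2H-chromen-6-yl}-2-methylpropan-1-one | CC(C)C(=O)c1c(O)c(CN(C)C)c2OC(C)(C)C=Cc2c1O
F6 | step 8 | 5-hydroxy-2,2-dimethyl-8-methylidene-6-(2-methylpropanoyl)-2H-chromen-7(8H)-one (ortho-quinone methide, not isolated) | CC(C)C(=O)C1=C(O)C2=C(OC(C)(C)C=C2)C(=C)C1=O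
F7 | step 7 | 1-[2,4,6-trihydroxy-3-(3-methylbuta-1,2-dien-1-yl)phenyl]-2-methylpropan-1-one (not isolated) | CC(C)C(=O)c1c(O)cc(O)c(C=C=C(C)C)c1O
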